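The route cuts the C3–C4 bond of the six-membered carbocycle. In the numbering used, C1 bears C7, C2 is the vinyl CH, C3 and C6 are the carbonyl carbons, and C4 and C5 are the oxirane carbons. The feature exploited is that C4 belongs to the three-membered oxirane ring. A carbanion there is configurationally stable and is locked on the face that also carries C6, so a normally electrophilic carbon becomes the nucleophile for acyl carbon C3. One operation, tin–lithium exchange then internal acylation, closes the carbocycle as the C3 enone with C4 retained. The precursor is an open-chain C4-stannyl epoxide whose C5 arm carries an acetal-protected C6 carbinol and a Z-configured C1=C2 Weinreb enamide.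

Key step: step 12

Assumption: the addition in step 10 gives both C6 epimers. The 6S epimer is drawn in 20–26, and the mixture can be carried on because C6 becomes a carbonyl carbon in step 15.

Step 1
Reactants: 1 propargyl alcohol; 2 (2E,6E)-farnesyl bromide
Product: 4 (5E,9E)-6,10,14-trimethylpentadeca-5,9,13-trien-2-yn-1-ol, via dimagnesium acetylide alkoxide 3 (not isolated)
Conditions: 1, EtMgBr (2.2 equiv), THF, 0 °C→rt; CuI (10 mol %), 2, 0→40 °C; aq NH4Cl
Reagents that add atoms: none
Why: Copper-catalysed SN2 allylation of an alkynyl Grignard reagent, in which the O,C-dimagnesium salt reacts only at carbon and attacks the unhindered primary terminus of the allylic bromide, so the skipped enyne forms without alcohol protection and the 2E,6E geometry is carried over.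

Step 2
Reactants: 4 enynol
Product: 6 (2Z,5E,9E)-3-iodo-6,10,14-trimethylpentadeca-2,5,9,13-tetraen-1-ol, via cyclic alkenylalanate 5 (not isolated)
Conditions: Red-Al (1.5 equiv), THF, 0 °C→rt; I2, THF, −78→0 °C; aq Na2S2O3/Rochelle salt
Reagents that add atoms: iodine, II
Why: Hydroxyl-directed trans-hydroalumination of a propargylic alcohol puts hydride on future C5 and aluminium on future C4 inside a five-membered alanate, and iodinolysis with retention leaves iodine cis to the carbinol carbon (future C6).

Step 3
Reactants: 6 Z-iodo allylic alcohol; 7 tributyltin chloride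
Product: 9 (2Z,5E,9E)-6,10,14-trimethyl-3-(tributylstannyl)pentadeca-2,5,9,13-tetraen-1-ol, via dilithio alkenyl alkoxide 8 (not isolated)
Conditions: t-BuLi (3.1 equiv), Et2O, −78 °C; 7 (1.2 equiv), −78 °C→rt; H2O; Et3N-washed silica
Reagents that add atoms: tributyltin chloride 7, CCCC[Sn](Cl)(CCCC)CCCC
Why: Iodine–lithium exchange on the lithium alkoxide gives a chelated, configurationally stable alkenyllithium that is stannylated at carbon with retention of alkene geometry, any O–Sn bond being hydrolysed on work-up.

Step 4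
Reactants: 9 Z-stannyl allylic alcohol
Product: 10 [(2R,3S)-3-[(2E,6E)-3,7,11-trimethyldodeca-2,6,10-trienyl]-3-(tributylstannyl)oxiran-2-yl]methanol
Conditions: Ti(OiPr)4 (20 mol %), D-(−)-DIPT (24 mol %), TBHP (2 equiv, decane), 4 Å MS, CH2Cl2, −20 °C
Reagents that add atoms: tert-butyl hydroperoxide, CC(C)(C)OO
Why: Katsuki–Sharpless asymmetric epoxidation touches only the allylic-alcohol alkene, and D-(−)-tartrate delivers oxygen to the face opposite to the one that L-(+)-tartrate uses in making (2S,3S)-epoxygeraniol, so syn addition to the Z-alkenylstannane sets C5 (R here) and C4 (S here) together with tin cis to C6.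

Step 5
Reactants: 10 stannyl epoxy alcohol
Product: 11 (2R,3S)-3-[(2E,6E)-3,7,11-trimethyldodeca-2,6,10-trienyl]-3-(tributylstannyl)oxirane-2-carbaldehyde
Conditions: DMP (1.3 equiv), NaHCO3, CH2Cl2, 0 °C→rt
Reagents that add atoms: none
Why: Buffered Dess–Martin oxidation is neutral enough for the epoxystannane and the triene, and the oxirane C5–H cannot enolise, so C5 is not at risk.

Step 6
Reactants: 12 but-2-yne-1,4-diol
Product: 13 4-(tert-butyldimethylsilyloxy)but-2-yn-1-ol
Conditions: 12 (3 equiv), TBSCl (1 equiv), imidazole, DMF, 0 °C→rt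
Reagents that add atoms: tert-butyldimethylsilyl chloride, CC(C)(C)[Si](C)(C)Cl
Why: Statistical monosilylation with the cheap diol in excess differentiates the future C7 oxygen (silylated) from the future C3 oxygen (free).

Step 7
Reactants: 13 mono-TBS butynediol
Product: 15 (Z)-4-(tert-butyldimethylsilyloxy)-3-iodobut-2-en-1-ol, via cyclic alkenylalanate 14 (not isolated)
Conditions: Red-Al (1.5 equiv), THF, 0 °C; I2, THF, −78→0 °C; aq Na2S2O3/Rochelle salt
Reagents that add atoms: iodine, II
Why: Trans-hydroalumination/iodination is steered by the single free hydroxyl, so iodine ends on C1 next to the silyloxymethyl group and cis to the C3 carbinol, while keeping the alanate at or below 0 °C prevents loss of silyloxide to an allene.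

Step 8
Reactants: 15 Z-iodo allylic alcohol
Product: 17 (Z)-4-(tert-butyldimethylsilyloxy)-3-iodobut-2-enoic acid, via enal 16 (not isolated)
Conditions: TEMPO (7 mol %), NaClO2 (2 equiv), NaOCl (2 mol %), MeCN/pH 6.7 phosphate buffer, 35 °C
Reagents that add atoms: sodium chlorite, [Na+].[O-]Cl=O
Why: TEMPO/chlorite oxidation of a primary alcohol to the acid consumes the enal as it forms, so the Z-β-iodo enal has no time to isomerise, and the near-neutral buffer leaves the TBS ether alone.

Step 9
Reactants: 17 Z-β-iodo acid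
Product: 18 (Z)-4-(tert-butyldimethylsilyloxy)-3-iodo-N-methoxy-N-methylbut-2-enamide
Conditions: MeNH(OMe)·HCl, EDCI·HCl, N-methylmorpholine, CH2Cl2, 0 °C→rt
Reagents that add atoms: N,O-dimethylhydroxylamine hydrochloride, CNOC.Cl
Why: Carbodiimide amide coupling with this weakly nucleophilic amine acylates nitrogen without addition–elimination at the iodo-bearing carbon, and installing the acyl group on the small robust fragment spares the epoxystannane all later oxidation steps.

Step 10
Reactants: 18 Z-β-iodo Weinreb enamide; 11 stannyl epoxy aldehyde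
Product: 20 (2Z,4S)-3-[(tert-butyldimethylsilyloxy)methyl]-4-hydroxy-N-methoxy-N-methyl-4-[(2R,3S)-3-[(2E,6E)-farnesyl]-3-(tributylstannyl)oxiran-2-yl]but-2-enamide, via alkenylmagnesium chloride 19 (not isolated)
Conditions: 18 (1.3 equiv), iPrMgCl·LiCl (1.25 equiv), THF, −40 °C; 11, −78→−40 °C; pH 7 buffer; crude 20 taken on at once
Reagents that add atoms: none
Why: Iodine–magnesium exchange (turbo-Grignard) is fast on Z-β-iodo-α,β-unsaturated carboxylic acid derivatives because the cis carbonyl oxygen chelates the sp2 carbanion and preserves its geometry, the 1,2-addition to the aldehyde forms C1–C6 with at most a modest Felkin–Anh bias at C6 that does not matter, and the magnesium alkoxide does not expel the amide nitrogen since that would reverse the usual magnesium-amide opening of lactones.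

Step 11
Reactants: 20 hydroxy enamide
Product: 21 (2Z,4S)-3-[(tert-butyldimethylsilyloxy)methyl]-N-methoxy-4-[(2-methoxypropan-2-yl)oxy]-N-methyl-4-[(2R,3S)-3-[(2E,6E)-farnesyl]-3-(tributylstannyl)oxiran-2-yl]but-2-enamide
Conditions: 2-methoxypropene (5 equiv), PPTS (5 mol %), CH2Cl2, 0 °C; Et3N; Et3N-washed silica
Reagents that add atoms: 2-methoxypropene, COC(C)=C
Why: Acid-catalysed addition of the alcohol to an enol ether (MOP ketal formation) is rapid, creates no stereocentre, blocks lactonisation onto the cis amide, and gives C6 a lithium-coordinating group that, unlike a silyl ether, cannot migrate to a C4 carbanion.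

Step 12
Reactants: 21 C4-stannyl epoxide bearing the Z-enamide
Product: 24 (1R,5S,6R)-4-[(tert-butyldimethylsilyloxy)methyl]-5-[(2-methoxypropan-2-yl)oxy]-1-[(2E,6E)-farnesyl]-7-oxabicyclo[4.1.0]hept-3-en-2-one, via oxiranyllithium 22 (not isolated), via tetrahedral lithium chelate 23 (not isolated)
Conditions: n-BuLi (1.05 equiv, precooled), THF, −100 °C, 10 min; pH 7 phosphate buffer, −100 °C→rt
Reagents that add atoms: none
Why: Proposed new method: n-BuLi adds to tin and the stannate expels its best carbanion, the oxygen-bearing oxirane carbon C4 with its s-rich exocyclic orbital, as oxiranyllithium 22 plus Bu4Sn; 22 adds at once to the adjacent C3 amide carbonyl, which drains the reversible exchange, and the N,O-chelated adduct 23 persists until the buffered quench releases the enone, so over-addition cannot occur. The closest known reactions are tin–lithium exchange of epoxystannanes with retentive capture by external aldehydes or ketones, and Parham-type cyclisations of aryl- or alkenyllithiums onto Weinreb amides, whose combination at an oxirane carbon is untested. The new C3–C4 bond closes the C1–C6 carbocycle in a 6-exo-trig mode, helped by the cis-substituted oxirane and the Z C1=C2 alkene, which already hold the chain in a U shape. No new stereocentre forms: C4 reacts with retention because a carbanion in a three-membered ring inverts slowly and only the cis-fused bicycle is geometrically possible, so C4 stays tied to C5 as set in step 4. The step needs butyllithium to attack tin rather than the amide carbonyl, the enamide β-carbon or the γ-hydrogens, which the two acetal oxygens at C6 favour by pre-complexing the reagent next to the cis tin, with −100 °C and one equivalent as further safeguards. It also needs acylation to outrun α-elimination to a carbenoid, and because a C6 silyl ether would offer the anion a competing 1,4 O→C silyl shift, C6 carries the non-transferable ketal.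

Step 13
Reactants: 24 protected epoxyquinol enone
Product: 25 (1R,5S,6R)-5-hydroxy-4-(hydroxymethyl)-1-[(2E,6E)-farnesyl]-7-oxabicyclo[4.1.0]hept-3-en-2-one
Conditions: CSA (20 mol %), MeOH, 0 °C→rt
Reagents that add atoms: none
Why: Acid-catalysed methanolysis removes the very labile MOP ketal and the primary allylic TBS ether in one operation under conditions too mild to protonate the trisubstituted alkenes or open the oxirane, which the adjacent carbonyl deactivates.

Step 14
Reactants: 25 epoxyquinol diol
Product: 26 [(1R,2S,6R)-2-hydroxy-5-oxo-6-[(2E,6E)-farnesyl]-7-oxabicyclo[4.1.0]hept-3-en-3-yl]methyl acetate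
Conditions: AcCl (1.05 equiv), 2,4,6-collidine, CH2Cl2, −78 °C
Reagents that add atoms: acetyl chloride, CC(=O)Cl
Why: Sterically controlled acylation at low temperature distinguishes the unhindered primary C7 hydroxyl from the secondary C6 hydroxyl flanked by the oxirane.

Step 15
Reactants: 26 C7 monoacetate
Product: 27 target CNP0301406.1, [(1S,6R)-2,5-dioxo-6-[(2E,6E)-farnesyl]-7-oxabicyclo[4.1.0]hept-3-en-3-yl]methyl acetate
Conditions: DMP (1.5 equiv), NaHCO3, CH2Cl2, 0 °C→rt
Reagents that add atoms: none
Why: Dess–Martin oxidation turns the remaining C6 carbinol into the second carbonyl under neutral conditions that spare the base-sensitive epoxy-enedione, erasing the C6 stereocentre and leaving C4 (R) and C5 (S, by changed priorities only) as set in step 4.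

Compound list
1 | prop-2-yn-1-ol (propargyl alcohol) | C#CCO | starting material
2 | (2E,6E)-farnesyl bromide | BrC/C=C(\C)CC/C=C(\C)CCC=C(C)C | starting material
3 | O,C-bis(bromomagnesium) derivative of 1 | Br[Mg]OCC#C[Mg]Br | intermediate
4 | (5E,9E)-6,10,14-trimethylpentadeca-5,9,13-trien-2-yn-1-ol | OCC#CC/C=C(\C)CC/C=C(\C)CCC=C(C)C | intermediate
5 | sodium cyclic alkenylalanate from 4 (five-membered O–Al–C ring, Al on future C4) | [Na+].COCCO[Al-]1(OCCOC)OCC=C1C/C=C(\C)CC/C=C(\C)CCC=C(C)C | intermediate
6 | (2Z,5E,9E)-3-iodo-6,10,14-trimethylpentadeca-2,5,9,13-tetraen-1-ol | OC/C=C(\I)C/C=C(\C)CC/C=C(\C)CCC=C(C)C | intermediate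
7 | tributyltin chloride | CCCC[Sn](Cl)(CCCC)CCCC | starting material
8 | O,C-dilithio derivative of 6 (Li cis to CH2OLi) | [Li]OC/C=C(\[Li])C/C=C(\C)CC/C=C(\C)CCC=C(C)C | intermediate
9 | (2Z,5E,9E)-6,10,14-trimethyl-3-(tributylstannyl)pentadeca-2,5,9,13-tetraen-1-ol | OC/C=C(\[Sn](CCCC)(CCCC)CCCC)C/C=C(\C)CC/C=C(\C)CCC=C(C)C | intermediate
10 | [(2R,3S)-3-farnesyl-3-(tributylstannyl)oxiran-2-yl]methanol (C4 S, C5 R, tin cis to CH2OH) | CCCC[Sn](CCCC)(CCCC)[C@]1(C/C=C(\C)CC/C=C(\C)CCC=C(C)C)O[C@@H]1CO | intermediate
11 | (2R,3S)-3-farnesyl-3-(tributylstannyl)oxirane-2-carbaldehyde | CCCC[Sn](CCCC)(CCCC)[C@]1(C/C=C(\C)CC/C=C(\C)CCC=C(C)C)O[C@@H]1C=O | intermediate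
12 | but-2-yne-1,4-diol | OCC#CCO | starting material
13 | 4-(tert-butyldimethylsilyloxy)but-2-yn-1-ol | OCC#CCO[Si](C)(C)C(C)(C)C | intermediate
14 | sodium cyclic alkenylalanate from 13 (Al on future C1) | [Na+].COCCO[Al-]1(OCCOC)OCC=C1CO[Si](C)(C)C(C)(C)C | intermediate
15 | (Z)-4-(tert-butyldimethylsilyloxy)-3-iodobut-2-en-1-ol | OC/C=C(\I)CO[Si](C)(C)C(C)(C)C | intermediate
16 | (Z)-4-(tert-butyldimethylsilyloxy)-3-iodobut-2-enal | O=C/C=C(\I)CO[Si](C)(C)C(C)(C)C | intermediate
17 | (Z)-4-(tert-butyldimethylsilyloxy)-3-iodobut-2-enoic acid | OC(=O)/C=C(\I)CO[Si](C)(C)C(C)(C)C | intermediate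
18 | (Z)-4-(tert-butyldimethylsilyloxy)-3-iodo-N-methoxy-N-methylbut-2-enamide | CON(C)C(=O)/C=C(\I)CO[Si](C)(C)C(C)(C)C | intermediate
19 | alkenylmagnesium chloride from 18 (Mg cis to the amide carbonyl) | CON(C)C(=O)/C=C(\[Mg]Cl)CO[Si](C)(C)C(C)(C)C | intermediate
20 | Z-hydroxy enamide (C4 S, C5 R, C6 S drawn), C6–OH, C7–OTBS | CCCC[Sn](CCCC)(CCCC)[C@]1(C/C=C(\C)CC/C=C(\C)CCC=C(C)C)O[C@@H]1[C@@H](O)/C(CO[Si](C)(C)C(C)(C)C)=C\C(=O)N(C)OC | intermediate
21 | key-step precursor: C4-tributylstannyl epoxide, C6–O-MOP, C7–OTBS, Z-Weinreb enamide (C4 S, C5 R, C6 S drawn) | CCCC[Sn](CCCC)(CCCC)[C@]1(C/C=C(\C)CC/C=C(\C)CCC=C(C)C)O[C@@H]1[C@@H](OC(C)(C)OC)/C(CO[Si](C)(C)C(C)(C)C)=C\C(=O)N(C)OC | intermediate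
22 | C4-oxiranyllithium from 21 (Li in the place of tin) | [Li][C@]1(C/C=C(\C)CC/C=C(\C)CCC=C(C)C)O[C@@H]1[C@@H](OC(C)(C)OC)/C(CO[Si](C)(C)C(C)(C)C)=C\C(=O)N(C)OC | intermediate
23 | cyclised tetrahedral lithium chelate (C3 bears OLi and N(OMe)Me, C3 configuration open) | CON(C)C1(O[Li])C=C(CO[Si](C)(C)C(C)(C)C)[C@H](OC(C)(C)OC)[C@H]2O[C@@]12C/C=C(\C)CC/C=C(\C)CCC=C(C)C | intermediate
24 | key-step product: epoxyquinol C3 enone, C6–O-MOP, C7–OTBS (C4 R, C5 R, C6 S drawn) | O=C1C=C(CO[Si](C)(C)C(C)(C)C)[C@H](OC(C)(C)OC)[C@H]2O[C@@]12C/C=C(\C)CC/C=C(\C)CCC=C(C)C | intermediate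
25 | epoxyquinol diol (C6–OH, C7–OH) | O=C1C=C(CO)[C@H](O)[C@H]2O[C@@]12C/C=C(\C)CC/C=C(\C)CCC=C(C)C | intermediate
26 | epoxyquinol C7 monoacetate (C6–OH free) | O=C1C=C(COC(C)=O)[C@H](O)[C@H]2O[C@@]12C/C=C(\C)CC/C=C(\C)CCC=C(C)C | intermediate
27 | CNP0301406.1, (4R,5S)-epoxyquinone acetate | CC(=O)OCC1=CC(=O)[C@]2(C/C=C(\C)CC/C=C(\C)CCC=C(C)C)O[C@@H]2C1=O | target

Total step count: 15. Longest linear sequence: 11 steps (steps 1–5, then 10–15). Steps 6–9 build the second fragment in parallel.

Steps most likely to fail

1. Step 12. Butyllithium may add to the amide or deprotonate a γ-position faster than it exchanges tin. The oxiranyl anion may also decay by α-elimination before it is acylated.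
The fallback uses known chemistry, sets out from 10 and rejoins at 25. It also needs enal 16, prepared separately from 15 with MnO2. The C3–C4 bond is made with the electrophile outside the molecule, and the ring is closed at C1–C6 instead.
Treating 10 with n-BuLi (2.2 equiv, THF, −90 °C) gives, by alkoxide-assisted tin–lithium exchange, the dilithio epoxy alkoxide F1. This is captured with retention by 16 to give the epoxy diol F2 as C3 epimers. Swern oxidation activates both carbinols before base is added, so no lactol intervenes, and it gives the keto aldehyde F3. An intramolecular Nozaki–Hiyama–Kishi reaction (CrCl2, cat. NiCl2, DMF, high dilution) joins C1 to C6 and gives the C6-hydroxy enone F4. CSA/MeOH then removes the TBS group to give 25.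

2. Step 10. The amide-bearing alkenylmagnesium may decay by loss of silyloxide or by self-acylation before it reaches the hindered aldehyde.
The fallback sets out from 15 and 11 and rejoins at 20, bringing C3 in at the alcohol level. Compound 15 is deprotonated with n-BuLi and exchanged with t-BuLi (Et2O, −78 °C) to the dilithio alkenyl alkoxide F5. This adds to 11 to give the Z-ene-1,4-diol F6. TEMPO/PhI(OAc)2 oxidises the primary allylic alcohol and the derived lactol to the butenolide F7. Aminolysis with N,O-dimethylhydroxylamine hydrochloride/AlMe3 (CH2Cl2, 0 °C) opens the lactone to 20, which is protected at once as in step 11.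

3. Step 4. The bulky stannyl group in the cis position may slow turnover and erode facial selectivity, and the titanium Lewis acid may promote loss of tin.
The fallback sets out from 9 and rejoins at 10. Hydroxyl-directed epoxidation with VO(acac)2/TBHP gives the racemate, that is 10 together with its antipodal epoxy alcohol F8. A lipase-catalysed acylation with vinyl acetate follows, with the enzyme chosen by screening so that the antipode reacts. This converts F8 into the antipodal epoxy acetate F9, which is removed by chromatography to leave 10.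

Further compounds
F1 | step 12 | dilithio epoxy alkoxide from 10 | [Li]OC[C@H]1O[C@]1([Li])C/C=C(\C)CC/C=C(\C)CCC=C(C)C
F2 | step 12 | epoxy diol (C6 primary OH, C3 secondary OH, Z-vinyl iodide at C1) | OC[C@H]1O[C@@]1(C/C=C(\C)CC/C=C(\C)CCC=C(C)C)C(O)/C=C(\I)CO[Si](C)(C)C(C)(C)C
F3 | step 12 | keto aldehyde (C3 ketone, C6 aldehyde) | O=C[C@H]1O[C@@]1(C/C=C(\C)CC/C=C(\C)CCC=C(C)C)C(=O)/C=C(\I)CO[Si](C)(C)C(C)(C)C
F4 | step 12 | C6-hydroxy enone with C7–OTBS | O=C1C=C(CO[Si](C)(C)C(C)(C)C)[C@H](O)[C@H]2O[C@@]12C/C=C(\C)CC/C=C(\C)CCC=C(C)C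
F5 | step 10 | dilithio alkenyl alkoxide from 15 | [Li]OC/C=C(\[Li])CO[Si](C)(C)C(C)(C)C
F6 | step 10 | Z-ene-1,4-diol | CCCC[Sn](CCCC)(CCCC)[C@]1(C/C=C(\C)CC/C=C(\C)CCC=C(C)C)O[C@@H]1[C@@H](O)/C(CO[Si](C)(C)C(C)(C)C)=C\CO
F7 | step 10 | butenolide | CCCC[Sn](CCCC)(CCCC)[C@]1(C/C=C(\C)CC/C=C(\C)CCC=C(C)C)O[C@@H]1[C@H]2OC(=O)C=C2CO[Si](C)(C)C(C)(C)C
F8 | step 4 | antipodal epoxy alcohol (ent-10) | CCCC[Sn](CCCC)(CCCC)[C@@]1(C/C=C(\C)CC/C=C(\C)CCC=C(C)C)O[C@H]1CO
F9 | step 4 | antipodal epoxy acetate | CCCC[Sn](CCCC)(CCCC)[C@@]1(C/C=C(\C)CC/C=C(\C)CCC=C(C)C)O[C@H]1COC(C)=O
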